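**Plan**
1. Retrosynthesis, last events first: the hydroxyl of the hydroxyquinone ring (ring C) comes from a methyl vinylogous ester; both quinones come from a naphthalene-1,4-diol (ring A) and a 1,3,4-trimethoxynaphthalene (rings C/D) by oxidation with (NH4)2Ce(NO3)6.
2. Ring A (the ester-bearing quinone ring) is cut at C1–C2, the bond from a ketone carbon to the ester-bearing carbon, and C1 is rejoined to C3. This contracts ring A to the five-membered ring of a 2-aryl-2-(methoxycarbonylmethyl)indane-1,3-dione.
3. The feature that allows this: in ring A, C1(=O)–C2–CO2Me is a β-keto ester (a Dieckmann bond), and C3 lies between the two benzo-ring carbonyls C1 and C4. C3 can therefore be C2 of a non-enolisable indane-1,3-dione, which methoxide opens by retro-Claisen cleavage.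
4. Further cuts: the bond from the quaternary dione carbon to CH2 (alkylation with methyl bromoacetate), then the 2-arylindane-1,3-dione into phthalide and an aryl aldehyde; the aldehyde comes from 2-methoxy-1,4-naphthoquinone via 1,2,4-trimethoxynaphthalene.
5. Forward order: rings C/D are present, masked, from the start; the five-membered dione ring is built on phthalide (ring B); a one-carbon expansion gives six-membered ring A; oxidation and unmasking follow.
6. Stereochemistry: none to set. The target has no stereocentre, and the stereocentres of the ring-expansion intermediates vanish on aromatisation.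

Key step: step 5

Assumption: the target is drawn without stereodescriptors, so the quinone–quinone biaryl axis is treated as configurationally unspecified and no axial control is planned.

**Route**

Step 1
Reactants: 1 2-methoxy-1,4-naphthoquinone
Product: 3 1,2,4-trimethoxynaphthalene, via 2-methoxynaphthalene-1,4-diol 2 (not isolated)
Conditions: Na2S2O4, Bu4NBr (cat.), THF/H2O, rt; then KOH (aq), Me2SO4, 0 °C → rt, N2
Reagents that add atoms: dimethyl sulfate, COS(=O)(=O)OC
Why: Na2S2O4 reduces the quinone to hydroquinone 2, whose two phenoxides are O-methylated by dimethyl sulfate under phase transfer (Williamson ether synthesis), a standard reductive methylation of naphthoquinones.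

Step 2
Reactants: 3 1,2,4-trimethoxynaphthalene
Product: 5 1,3,4-trimethoxynaphthalene-2-carbaldehyde, via (1,3,4-trimethoxynaphthalen-2-yl)lithium 4 (not isolated)
Conditions: n-BuLi, TMEDA, THF, 0 °C; DMF, −78 °C → rt; 1 M HCl
Reagents that add atoms: N,N-dimethylformamide, CN(C)C=O
Why: Directed ortho-lithiation should occur at the only C–H flanked by two methoxy groups (C3 of 3), and aryllithium 4 is formylated by DMF (Bouveault formylation).

Step 3
Reactants: 5 1,3,4-trimethoxynaphthalene-2-carbaldehyde; 6 phthalide
Product: 9 2-(1,3,4-trimethoxynaphthalen-2-yl)-1H-indene-1,3(2H)-dione, via (Z)-3-arylidenephthalide 7 (not isolated), via methyl 2-(arylacetyl)benzoate 8 (not isolated)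
Conditions: NaOMe, MeOH, ethyl propionate, reflux; then 2 M HCl
Reagents that add atoms: none
Why: Classical phthalide–aldehyde condensation, in which aldol condensation of the phthalide anion with 5 gives arylidenephthalide 7, methoxide opens the enol lactone to keto ester 8, and its enolate closes by Claisen condensation to the 2-arylindane-1,3-dione, set free on acidification.

Step 4
Reactants: 9 2-(1,3,4-trimethoxynaphthalen-2-yl)-1H-indene-1,3(2H)-dione; 10 methyl bromoacetate
Product: 11 methyl 2-[1,3-dioxo-2-(1,3,4-trimethoxynaphthalen-2-yl)-2,3-dihydro-1H-inden-2-yl]acetate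
Conditions: K2CO3, NaI (cat.), acetone, reflux
Reagents that add atoms: none
Why: SN2 C-alkylation of the soft, delocalised 2-arylindane-1,3-dione enolate by the α-halo ester (the iodide forms in the flask by Finkelstein exchange), C-attack being favoured because O-alkylation would give a cross-conjugated indenone enol ether.

Step 5
Reactants: 11 methyl 2-[1,3-dioxo-2-(1,3,4-trimethoxynaphthalen-2-yl)-2,3-dihydro-1H-inden-2-yl]acetate
Product: 14 methyl 1,4-dihydroxy-3-(1,3,4-trimethoxynaphthalen-2-yl)naphthalene-2-carboxylate, via open-chain keto diester 12 (not isolated), via cyclic diketo ester 13 (not isolated)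
Conditions: NaOMe (3 equiv), dry MeOH/THF, reflux, Ar; then degassed 1 M HCl, 0 °C
Reagents that add atoms: none
Why: Methoxide adds to one of the two mirror-related ring ketones of the non-enolisable 1,3-dione 11, and retro-Claisen cleavage of the bond to the quaternary carbon opens the five-membered ring to keto diester 12; proton exchange gives the side-chain ester enolate, which closes onto the new methyl benzoate carbonyl (Dieckmann condensation) to the six-membered β-keto ester 13, and enolisation of both ring ketones aromatises it to the naphthalene-1,4-diol 14 (direct 3-exo attack of the same enolate on the ketone and opening of the cyclopropanolate would lead to the same ring). The closest known reaction type is the Gabriel–Colman rearrangement, that is, the alkoxide-induced retro-Claisen/Dieckmann ring enlargement of a five-membered 1,3-dicarbonyl ring that carries a CH2CO2R arm. The one ring closed is six-membered ring A, formed in a 6-(enolexo)-exo-trig closure. No stereocentre survives: the stereocentres of 12 and 13 are not controlled and are erased by aromatisation. The step needs attack on a ring ketone and not on the ester (ester attack is degenerate in MeOH) and six-membered, not five-membered, reclosure; the second is secured because return to 11 is only the reverse reaction, while 13 is drained as its doubly stabilised salt (β-keto ester enolate, then aromatic diolate). The aryl methyl ethers are inert to methoxide, and air is kept out so that the electron-rich diol is not oxidised in base.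

Step 6
Reactants: 14 methyl 1,4-dihydroxy-3-(1,3,4-trimethoxynaphthalen-2-yl)naphthalene-2-carboxylate
Product: 15 methyl 3-(3-methoxy-1,4-dioxo-1,4-dihydronaphthalen-2-yl)-1,4-dioxo-1,4-dihydronaphthalene-2-carboxylate
Conditions: (NH4)2Ce(NO3)6 (5 equiv), MeCN/H2O, 0 °C
Reagents that add atoms: water, O
Why: (NH4)2Ce(NO3)6 oxidises the hydroquinone ring to the quinone and oxidatively demethylates the para-dimethoxy pair of the trimethoxynaphthalene (water attacks the arene radical cation and two methanol are lost), while the remaining methoxy group stays as a vinylogous ester and the methyl ester is untouched.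

Step 7
Reactants: 15 methyl 3-(3-methoxy-1,4-dioxo-1,4-dihydronaphthalen-2-yl)-1,4-dioxo-1,4-dihydronaphthalene-2-carboxylate
Product: 16 methyl 3-(3-hydroxy-1,4-dioxo-1,4-dihydronaphthalen-2-yl)-1,4-dioxo-1,4-dihydronaphthalene-2-carboxylate
Conditions: LiOH (2.2 equiv), THF/H2O, 0 °C; then 1 M HCl
Reagents that add atoms: lithium hydroxide, [Li+].[OH-]
Why: Hydroxide adds to the methoxy-bearing carbon of the vinylogous ester and expels methoxide (addition–elimination), the product leaving the equilibrium as its stabilised hydroxyquinone anion, while the methyl ester, flanked by a quinone carbonyl and the biaryl axis, should be too hindered for saponification at 0 °C.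

**Compound list**
1 | 2-methoxy-1,4-naphthoquinone | COC1=CC(=O)c2ccccc2C1=O | starting material
2 | 2-methoxynaphthalene-1,4-diol | COc1cc(O)c2ccccc2c1O | intermediate
3 | 1,2,4-trimethoxynaphthalene | COc1cc(OC)c2ccccc2c1OC | intermediate
4 | (1,3,4-trimethoxynaphthalen-2-yl)lithium | [Li]c1c(OC)c(OC)c2ccccc2c1OC | intermediate
5 | 1,3,4-trimethoxynaphthalene-2-carbaldehyde | COc1c(C=O)c(OC)c(OC)c2ccccc12 | intermediate
6 | phthalide (2-benzofuran-1(3H)-one) | O=C1OCc2ccccc12 | starting material
7 | (Z)-3-[(1,3,4-trimethoxynaphthalen-2-yl)methylidene]-2-benzofuran-1(3H)-one | O=C1O/C(=C\c2c(OC)c(OC)c3ccccc3c2OC)c2ccccc12 | intermediate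
8 | methyl 2-[2-(1,3,4-trimethoxynaphthalen-2-yl)acetyl]benzoate | COC(=O)c1ccccc1C(=O)Cc1c(OC)c(OC)c2ccccc2c1OC | intermediate
9 | 2-(1,3,4-trimethoxynaphthalen-2-yl)-1H-indene-1,3(2H)-dione | O=C1C(c2c(OC)c(OC)c3ccccc3c2OC)C(=O)c2ccccc12 | intermediate
10 | methyl bromoacetate | COC(=O)CBr | starting material
11 | methyl 2-[1,3-dioxo-2-(1,3,4-trimethoxynaphthalen-2-yl)-2,3-dihydro-1H-inden-2-yl]acetate | COC(=O)CC1(c2c(OC)c(OC)c3ccccc3c2OC)C(=O)c2ccccc2C1=O | intermediate
12 | methyl 2-[4-methoxy-4-oxo-2-(1,3,4-trimethoxynaphthalen-2-yl)butanoyl]benzoate (racemic, stereocentre not set) | COC(=O)CC(C(=O)c1ccccc1C(=O)OC)c1c(OC)c(OC)c2ccccc2c1OC | intermediate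
13 | methyl 1,4-dioxo-3-(1,3,4-trimethoxynaphthalen-2-yl)-1,2,3,4-tetrahydronaphthalene-2-carboxylate (stereocentres not set) | COC(=O)C1C(c2c(OC)c(OC)c3ccccc3c2OC)C(=O)c2ccccc2C1=O | intermediate
14 | methyl 1,4-dihydroxy-3-(1,3,4-trimethoxynaphthalen-2-yl)naphthalene-2-carboxylate | COC(=O)c1c(O)c2ccccc2c(O)c1-c1c(OC)c(OC)c2ccccc2c1OC | intermediate
15 | methyl 3-(3-methoxy-1,4-dioxo-1,4-dihydronaphthalen-2-yl)-1,4-dioxo-1,4-dihydronaphthalene-2-carboxylate | COC(=O)C1=C(C2=C(OC)C(=O)c3ccccc3C2=O)C(=O)c2ccccc2C1=O | intermediate
16 | methyl 3-(3-hydroxy-1,4-dioxo-1,4-dihydronaphthalen-2-yl)-1,4-dioxo-1,4-dihydronaphthalene-2-carboxylate | COC(=O)C1=C(C2=C(O)C(=O)c3ccccc3C2=O)C(=O)c2ccccc2C1=O | target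

**Totals**
Total step count: 7. Longest linear sequence: 7 steps (1 → 16).

**Steps most likely to fail**

Step 4. C-alkylation at the carbon next to the di-ortho-methoxyaryl group may be slow, and O-alkylation of the enolate may take over. The fallback sets out from 3 and comes back at 11; it builds the quaternary carbon by C-arylation and also bypasses step 3. Lithiation of 3 as in step 2 (giving 4), quench with B(OMe)3 and aqueous HCl should give (1,3,4-trimethoxynaphthalen-2-yl)boronic acid F1. Boron-to-lead exchange with Pb(OAc)4 and Hg(OAc)2 (cat.) in CHCl3 should give (1,3,4-trimethoxynaphthalen-2-yl)lead triacetate F2. Separately, commercial indane-1,3-dione, methyl glyoxylate and Hantzsch ester with L-proline (cat.) in CH2Cl2 should give, through the Knoevenagel alkylidene methyl 2-(1,3-dioxo-1,3-dihydro-2H-inden-2-ylidene)acetate F3, the reduced dione methyl 2-(1,3-dioxo-2,3-dihydro-1H-inden-2-yl)acetate F4. Pinhey arylation of F4 with F2 (pyridine, CHCl3, 40 °C) forms the aryl–carbon bond by ligand coupling on lead, which can only arylate at carbon, and should deliver 11.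

Step 5. The sequence may stop at the ring-opened stage, or the opened ester may be saponified by adventitious water instead of reclosing to the six-membered ring. The fallback sets out from 5 and comes back at 14, forming ring A by annulation instead of rearrangement. Wittig olefination of 5 with methyl (triphenylphosphoranylidene)acetate (toluene, 80 °C) should give methyl (E)-3-(1,3,4-trimethoxynaphthalen-2-yl)prop-2-enoate F5. Hauser–Kraus annulation of F5 with the anion of commercial 3-(phenylsulfonyl)-2-benzofuran-1(3H)-one (LiOtBu, THF, −78 °C → rt) proceeds by Michael addition, Dieckmann closure onto the lactone carbonyl and loss of sulfinate, and should give 14.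

Step 7. Chemoselectivity may be lost through attack of hydroxide on the ester-bearing quinone or saponification of the methyl ester. The fallback sets out from 14 and comes back at 16, unmasking before oxidation so that no methoxyquinone has to be hydrolysed. Treatment of 14 with BBr3 (CH2Cl2, −78 → 0 °C), which normally spares methyl esters at low temperature, should cleave the three aryl methyl ethers to methyl 1,4-dihydroxy-3-(1,3,4-trihydroxynaphthalen-2-yl)naphthalene-2-carboxylate F6. Oxidation of F6 with Ag2O (Et2O/MeCN, rt) should convert the hydroquinone ring to the quinone and the trihydroxynaphthalene to the hydroxyquinone, giving 16 directly.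

**Further compounds**
F1 | step 4 | (1,3,4-trimethoxynaphthalen-2-yl)boronic acid | OB(O)c1c(OC)c(OC)c2ccccc2c1OC
F2 | step 4 | (1,3,4-trimethoxynaphthalen-2-yl)lead triacetate | CC(=O)O[Pb](OC(C)=O)(OC(C)=O)c1c(OC)c(OC)c2ccccc2c1OC
F3 | step 4 | methyl 2-(1,3-dioxo-1,3-dihydro-2H-inden-2-ylidene)acetate | COC(=O)C=C1C(=O)c2ccccc2C1=O
F4 | step 4 | methyl 2-(1,3-dioxo-2,3-dihydro-1H-inden-2-yl)acetate | COC(=O)CC1C(=O)c2ccccc2C1=O
F5 | step 5 | methyl (E)-3-(1,3,4-trimethoxynaphthalen-2-yl)prop-2-enoate | COC(=O)/C=C/c1c(OC)c(OC)c2ccccc2c1OC
F6 | step 7 | methyl 1,4-dihydroxy-3-(1,3,4-trihydroxynaphthalen-2-yl)naphthalene-2-carboxylate | COC(=O)c1c(O)c2ccccc2c(O)c1-c1c(O)c(O)c2ccccc2c1O
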